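The runs stem from a simulated flask on assumed constants, noise included.

A small charge of acid, 2.00 mM, stood with 20 mM of substrate in a closed, stirred flask, and I had the earlier runs to go on.

| setting | midnight | winter | dusk | flask |
|---|---|---|---|---|
| substrate | 20 mM | 20 mM | 40 mM | 20 mM |
| acid | 1.3 mM | 3 mM | 2 mM | 2.00 mM |
| remark | run made earlier | run made earlier | run made earlier |  |
| time |  |  |  | 5.0 min |

| run | time / min | substrate / % | product / % |
|---|---|---|---|
| midnight | 0.833 | 74 | 7 |
| midnight | 1.50 | 62 | 13 |
| midnight | 2.50 | 44 | 23 |
| midnight | 3.00 | 35 | 25 |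
| midnight | 4.00 | 32 | 29 |
| winter | 0.833 | 66 | 20 |
| winter | 1.50 | 49 | 26 |
| winter | 2.50 | 37 | 35 |
| winter | 3.00 | 31 | 41 |
| winter | 4.00 | 21 | 46 |
| dusk | 0.333 | 79 | 6 |
| dusk | 0.667 | 65 | 10 |
| dusk | 1.00 | 51 | 13 |
| dusk | 2.00 | 35 | 19 |
| dusk | 4.00 | 18 | 29 |

(scatter of a reading: 2 percentage points)

- acid is the free proton; pH is minus the decimal logarithm of its molar concentration

- part of the substrate that has reacted at 5.0 min
- pH of the solution at 5.0 min

I worked with the fraction left and not the fraction made, and took as my measure the fall rate (an apparent first-order constant), which is the natural logarithm of one over the fraction of substrate left, divided by the time. At their last readings, at 4.00 min, the midnight run read 0.285 min⁻¹ and the winter run 0.390 min⁻¹; both had the flask's substrate, and their acid charges lay on either side of the flask's, so I interpolated in a straight line to 0.328 min⁻¹. With that I reckoned 19.4% of the substrate left in the flask at 5.0 min, so 80.6% reacted.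

The forecast gave a lower figure than mine, 78.5% reacted, with pH 2.73, and said: “The share going to product rises with acid and falls with loading.”

The flask gave 78.3% reacted and pH 2.70, so the forecast held.

    2 substrate → homo dimer (k = 0.120 M⁻¹ s⁻¹)
    substrate → weak acid + product (k = 6.40 × 10⁻⁴ s⁻¹)
    crystals ⇌ weak acid, rate k3*(cs3 - [weak acid]) while solid is left; crystals form when [weak acid] > cs3 (solubility = 0.200 mM, k = 0.510 s⁻¹)
    substrate + acid → weak acid + acid + product (k = 1.10 M⁻¹ s⁻¹)
    weak acid ⇌ conjugate base + acid, settled at all times (K = 6.30 × 10⁻⁶ M)

The flask's own fall rate, from the 22% of substrate left at 5.00 min, came to 0.306 min⁻¹, lower than the 0.328 min⁻¹ I had read from the runs, and in that flask the step of substrate with acid used substrate at 0.46 of the rate of the step to homo dimer just after the start and at 0.87 of it at 1.68 min. For the neighbouring flask, the same charge stopped at 3.0 min, my fall rate gave 62.6% reacted, and that flask gave 64.2%, a fall rate of 0.343 min⁻¹, higher than the 0.306 min⁻¹ of the flask read at 5.0 min.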